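If the substrate takes coupling partner first, count what that leaves over.

| flask | substrate | fresh partner | coupling partner | remark | time |
|---|---|---|---|---|---|
| eta | 0.024 M | 0.020 M (fed, over 15 s) | 0.050 M | run made earlier |  |
| epsilon | 0.051 M | 0.020 M (fed, over 15 s) | 0.050 M | run made earlier |  |
| theta | 0.020 M | 0.020 M (fed, over 15 s) | 0.099 M | run made earlier |  |
| autumn | 0.040 M | 0.0200 M (fed, over 15 s) | 0.0500 M |  | 2.0 min |
| spring | 0.040 M | 0.0200 M (fed, over 15 s) | 0.100 M |  | 2.0 min |
| dusk | 0.020 M | 0.0200 M (fed, over 15 s) | 0.0500 M |  | 2.0 min |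
| dawn | 0.020 M | 0.0200 M (fed, over 15 s) | 0.100 M |  | 2.0 min |

| run | time / s | open intermediate / % | target / % | substrate / % |
|---|---|---|---|---|
| eta | 10.0 | 97.5 | 2.2 | 0.8 |
| eta | 20.0 | 93.2 | 9.9 | 0 |
| eta | 30.0 | 82.8 | 17.2 | 1.2 |
| eta | 50.0 | 72.0 | 27.7 | 0 |
| eta | 80.0 | 62.7 | 38.9 | 0 |
| eta | 90.0 | 57.3 | 40.8 | 1.1 |
| eta | 120 | 54.6 | 45.7 | 0.4 |
| epsilon | 10.0 | 93.8 | 0 | 7.5 |
| epsilon | 20.0 | 94.2 | 0.2 | 4.9 |
| epsilon | 30.0 | 95.8 | 4.5 | 3.4 |
| epsilon | 50.0 | 95.0 | 2.3 | 5.7 |
| epsilon | 80.0 | 92.2 | 1.0 | 1.3 |
| epsilon | 90.0 | 94.2 | 0.6 | 3.9 |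
| epsilon | 120 | 94.1 | 0.9 | 4.6 |
| theta | 10.0 | 96.7 | 4.6 | 1.6 |
| theta | 30.0 | 72.0 | 28.2 | 0 |
| theta | 60.0 | 59.6 | 38.5 | 0.7 |
| theta | 80.0 | 55.3 | 45.6 | 1.3 |
| theta | 120 | 52.7 | 44.8 | 0 |

(scatter of a reading: 1 percentage point)

- a reading or a percentage of target counts all its forms, free or not

- ranking by amount of open intermediate, in percent of the substrate charged, from high to low, at 2.0 min (autumn / spring / dusk / dawn)
- the amount of open intermediate, in percent of the substrate charged of the flask you put first, at 2.0 min
- the amount of open intermediate, in percent of the substrate charged of the flask you put last, at 2.0 min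

In eta, open intermediate stands at 97.5% after 10.0 s with target at 2.2%, so take the opening as finished and subtract substrate from coupling partner. Epsilon then reckons with nothing free, because its substrate at 0.051 M exceeds its coupling partner at 0.050 M, and its target reads 0.9% at the last reading. Theta's target reads 45.6% at 80.0 s and 44.8% at 120 s although its free coupling partner exceeds the fresh charge, so take it that fresh partner also goes somewhere other than target.

Define the room of a flask, 83.3% in eta, as the smaller of free coupling partner and fresh partner, per substrate charged; that smaller one is the limiting reagent once the opening is over. Divide the last target reading by the room: the yield on room reads 54.8% in eta and 44.8% in theta. Reckon open intermediate as one minus yield times room. Use eta's yield at the lower coupling charge and theta's at the higher.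

Autumn has room 25.0%, giving 86.3%. Spring has 50.0%, giving 77.6%. Dawn has 100%, giving 55.2%. Dusk has 100%, giving 45.2%.

This reckoning parts from the forecast, autumn > dusk > spring > dawn with 72% first and 53.5% last, which called one pair “the least certain”.

The flasks give autumn > spring > dawn > dusk, at 79.7%, 64.3%, 53.1% and 50.8%. The reckoned order stands, but its values sit 6.6 percentage points high in autumn, 13 points high in spring, 2.1 points high in dawn and 5.6 points low in dusk.

    substrate + coupling partner → open intermediate (k = 35.9 M⁻¹ s⁻¹)
    coupling partner + fresh partner → second intermediate (k = 1.93 M⁻¹ s⁻¹)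
    open intermediate + second intermediate → target (k = 1.93 M⁻¹ s⁻¹)
    2 second intermediate → homo product (k = 3.15 M⁻¹ s⁻¹)
    crystals ⇌ target, rate k5*(cs5 - [target]) while solid is left; crystals form when [target] > cs5 (solubility = 12.0 mM, k = 3.64 s⁻¹)

In dusk at 0.00728 min, coupling partner goes to open intermediate 330 times as fast as to second intermediate. The substrate's half-life by the opening step is 0.48 s at that moment in dusk, far shorter than the 0.364 min by which the step from coupling partner and fresh partner to second intermediate has done the first 0.5 of its turnover up to 2.00 min. Dusk with 0.0050 M of fresh partner has room 25.0%, and eta's yield makes that 86.3% open intermediate; at 2.00 min that flask holds 80.7%.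

The runs were computed from invented constants.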